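**Assumptions**
- The SMILES defines only the three stereocentres (C3 of both halves, C1 of the tetrahydro half, all R). The two hindered isoquinoline–naphthalene axes are unspecified, so biaryl intermediates are carried as atropisomer mixtures (separable by HPLC at 14 and 16 if one atropisomer is wanted).
- Numbered compounds are those that supply skeleton. Ordinary reagents are named in the conditions.

## Retrosynthetic overview
1. The central binaphthol bond is made last, by anodic hetero-coupling of two 5-(naphthol-yl)isoquinoline monomers, followed by global O-debenzylation.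
2. Both monomers come from one common 5-naphthyl-6,8-bis(benzyloxy)-3,4-dihydroisoquinoline: trans-selective C=N reduction gives the tetrahydro half; peri-selective 8-O-debenzylation and O-methylation give the 8-OMe dihydro half.
3. The dihydroisoquinoline comes from Bischler–Napieralski closure; the aryl–naphthyl bond comes from aryllithium 1,2-addition to 5-methoxy-7-methyl-1,4-naphthoquinone and reductive aromatisation.
4. C3 is bought in a D-alaninol-derived cyclic sulfamidate opened by an aryl Grignard; C1 is set by 1,3-induction from C3.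
5. Ring order: naphthoquinone (Friedel–Crafts annulation) → biaryl naphthol → dihydroisoquinoline → tetrahydroisoquinoline (one half) → binaphthol.

## Route

**Step 1**
Reactants: 1, 4-chloro-3-methylphenol; 2, maleic anhydride
Product: 3, 8-chloro-5-hydroxy-7-methylnaphthalene-1,4-dione
Conditions: AlCl3/NaCl melt, 180 °C, 2 min; then 2 M HCl
Reagents that add atoms: none (all atoms from 1 and 2)
Why: Double Friedel–Crafts acylation (naphthoquinone annulation); the phenol directs the first acylation ortho (para is blocked by Cl) and closure can only occur at the one free adjacent carbon, fixing the 5-OH/7-Me pattern.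

**Step 2**
Reactants: 3
Product: 4, 5-hydroxy-7-methylnaphthalene-1,4-dione (7-methyljuglone)
Conditions: SnCl2·2H2O, 4 M HCl, THF, 60 °C; then aq FeCl3
Reagents that add atoms: none
Why: Reductive dehalogenation: the tin(II)-generated hydroquinone loses the peri chloride through its keto tautomer, and Fe(III) re-oxidises over-reduced material to the quinone.

**Step 3**
Reactants: 4
Product: 5, 5-methoxy-7-methylnaphthalene-1,4-dione
Conditions: MeI, Ag2O, CH2Cl2, rt, dark
Reagents that add atoms: iodomethane, CI
Why: Williamson-type O-methylation of the chelated peri phenol with MeI/Ag2O.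

**Step 4**
Reactants: 6, 1,3-bis(benzyloxy)-5-bromobenzene; 7, tert-butyl (R)-4-methyl-1,2,3-oxathiazolidine-3-carboxylate 2,2-dioxide
Product: 8, tert-butyl (R)-[1-(3,5-bis(benzyloxy)phenyl)propan-2-yl]carbamate
Conditions: 6, Mg, THF, 50 °C; then CuI (10 mol %), 7, THF, −30 °C → rt; then 10% aq citric acid, rt
Reagents that add atoms: none (all atoms from 6 and 7)
Why: Copper-catalysed SN2 ring opening of the cyclic sulfamidate at its primary carbon by the aryl Grignard, then mild hydrolysis of the N-sulfate; the (R) centre is bought in 7 and is not involved in the bond formation.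

**Step 5**
Reactants: 8
Product: 9, tert-butyl (R)-[1-(3,5-bis(benzyloxy)-2-bromophenyl)propan-2-yl]carbamate
Conditions: NBS (1.0 equiv), MeCN, 0 °C
Reagents that add atoms: N-bromosuccinimide, O=C1CCC(=O)N1Br
Why: Electrophilic aromatic bromination; the two positions ortho to the side chain are equivalent by symmetry and are much more accessible than the carbon between the two benzyloxy groups.

**Step 6**
Reactants: 9; 5
Product: 10, tert-butyl [(2R)-1-{3,5-bis(benzyloxy)-2-(1-hydroxy-5-methoxy-7-methyl-4-oxo-1,4-dihydronaphthalen-1-yl)phenyl}propan-2-yl]carbamate (p-quinol, mixture at the carbinol carbon)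
Conditions: MeLi (1.05 equiv), THF, −78 °C; t-BuLi (2.1 equiv), −78 °C; then 5 (1.3 equiv), −78 °C; aq NH4Cl
Reagents that add atoms: none (all atoms from 9 and 5)
Why: Br–Li exchange after N-deprotonation, then 1,2-addition of the aryllithium to the quinone carbonyl remote from OMe, which is more electrophilic (the other carbonyl is deactivated by the adjacent OMe) and far less hindered; the new carbinol centre is destroyed in step 7.

**Step 7**
Reactants: 10
Product: 11, tert-butyl (R)-[1-{3,5-bis(benzyloxy)-2-(4-hydroxy-5-methoxy-7-methylnaphthalen-1-yl)phenyl}propan-2-yl]carbamate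
Conditions: Zn dust, AcOH–THF (1:1), rt
Reagents that add atoms: none
Why: Dissolving-metal reduction of the p-quinol (a vinylogous α-hydroxy ketone) expels the tertiary OH and aromatises to the 4-aryl-1-naphthol; the biaryl axis forms as an atropisomer mixture.

**Step 8**
Reactants: 11
Product: 12, 4-{2-[(2R)-2-acetamidopropyl]-4,6-bis(benzyloxy)phenyl}-8-methoxy-6-methylnaphthalen-1-yl acetate
Conditions: 4 M HCl/dioxane, rt; evaporate; then Ac2O, pyridine, DMAP (cat.), rt
Reagents that add atoms: acetic anhydride, CC(=O)OC(C)=O
Why: Acidolytic Boc removal, then N- and O-acetylation; the acetamide is the Bischler–Napieralski precursor and the acetate shields the naphthol from POCl3.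

**Step 9**
Reactants: 12
Product: 13, 4-[(3R)-6,8-bis(benzyloxy)-1,3-dimethyl-3,4-dihydroisoquinolin-5-yl]-8-methoxy-6-methylnaphthalen-1-ol
Conditions: POCl3, 2,4,6-collidine, MeCN, 80 °C; then K2CO3, MeOH, rt
Reagents that add atoms: none
Why: Bischler–Napieralski cyclodehydration onto the only free ortho carbon, which is activated ortho/para by the two benzyloxy groups; basic methanolysis in the work-up frees the naphthol and C3 is untouched.

**Step 10**
Reactants: 13
Product: 14, 4-[(1R,3R)-6,8-bis(benzyloxy)-1,3-dimethyl-1,2,3,4-tetrahydroisoquinolin-5-yl]-8-methoxy-6-methylnaphthalen-1-ol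
Conditions: LiAlH4, AlMe3, THF, −78 → 0 °C
Reagents that add atoms: none (adds H only)
Why: Diastereoselective hydride reduction of the AlMe3-complexed cyclic imine, the established trans-selective protocol for 1,3-dimethyl-3,4-dihydroisoquinolines (NaBH4 gives cis); C1 (R) is set by 1,3-induction from the bought C3 centre.

**Step 11**
Reactants: 13
Product: 15, (3R)-6-(benzyloxy)-5-(4-hydroxy-5-methoxy-7-methylnaphthalen-1-yl)-1,3-dimethyl-3,4-dihydroisoquinolin-8-ol
Conditions: MgBr2·OEt2, Me2S, toluene, 50 °C
Reagents that add atoms: none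
Why: Chelation-directed debenzylation: Mg2+ held between the imine N and the peri 8-OBn oxygen (six-membered chelate) activates only that benzyl ether towards bromide, as is known for benzyl ethers ortho to a carbonyl; Me2S scavenges BnBr, and the non-chelated 6-OBn and the methyl ethers stay.

**Step 12**
Reactants: 15
Product: 16, 4-[(3R)-6-(benzyloxy)-8-methoxy-1,3-dimethyl-3,4-dihydroisoquinolin-5-yl]-8-methoxy-6-methylnaphthalen-1-ol
Conditions: TMSCHN2, i-Pr2NEt, MeOH–MeCN, 0 °C → rt
Reagents that add atoms: (trimethylsilyl)diazomethane, C[Si](C)(C)C=[N+]=[N-] (supplies the O-methyl carbon)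
Why: Diazoalkane O-methylation of the most acidic phenol (8-OH, conjugated to the imine); the peri-hydrogen-bonded naphthol is inert to diazoalkanes (as in mono-methylation of 1,8-naphthalenediol) and the imine nitrogen is not alkylated.

**Step 13**
Reactants: 16; 14
Product: 17, tri-O-benzylmichellamine F (14 and 16 joined through the naphthalene carbons ortho to each naphthol OH)
Conditions: 16·HBF4, Bu4NBF4 (0.1 M), CH2Cl2–HFIP 4:1, divided cell, graphite-felt anode/Pt cathode, 2 mA cm⁻², 2.1 F mol⁻¹, −40 °C; current off, then 14·HBF4 (1.3 equiv), −40 → 0 °C; aq Na2S2O4/NaHCO3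
Reagents that add atoms: none (all atoms from 16 and 14)
Why: Proposed new method: anodic "phenoxonium-pool" hetero-coupling — two-electron oxidation of the para-blocked naphthol of N-protonated 16 (its isoquinolinium ring and nitrogen are deactivated) gives a 4-aryl-naphthoxenium ion stored as its HFIP adduct; with the current off, the naphthol of 14 (ammonium salt, its C7 shielded between two OBn groups) attacks the only open electrophilic carbon, ortho to oxygen, and tautomerisation gives the unsymmetrical binaphthol, so neither homodimer forms and the more oxidisable product never sees the anode; the closest known chemistry is cation-pool electrolysis for arene cross-coupling, anodic p-quinol-ether formation, and HFIP/acid-promoted arylation of quinone monoacetals.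

**Step 14**
Reactants: 17
Product: 18, michellamine F
Conditions: BCl3, pentamethylbenzene, CH2Cl2, −78 °C; MeOH quench; aq NaHCO3
Reagents that add atoms: none
Why: Lewis-acid debenzylation with a cation scavenger at −78 °C removes the three aryl benzyl ethers while leaving aryl methyl ethers, the imine and all stereocentres untouched (hydrogenolysis is avoided because it would reduce the C=N).

## Compound list
1 | 4-chloro-3-methylphenol | Cc1cc(O)ccc1Cl | starting material
2 | maleic anhydride | O=C1OC(=O)C=C1 | starting material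
3 | 8-chloro-5-hydroxy-7-methylnaphthalene-1,4-dione | O=C1C=CC(=O)c2c1c(O)cc(C)c2Cl | intermediate
4 | 5-hydroxy-7-methylnaphthalene-1,4-dione | O=C1C=CC(=O)c2c(O)cc(C)cc12 | intermediate
5 | 5-methoxy-7-methylnaphthalene-1,4-dione | COc1cc(C)cc2C(=O)C=CC(=O)c12 | intermediate
6 | 1,3-bis(benzyloxy)-5-bromobenzene | Brc1cc(OCc2ccccc2)cc(OCc2ccccc2)c1 | starting material
7 | tert-butyl (R)-4-methyl-1,2,3-oxathiazolidine-3-carboxylate 2,2-dioxide | C[C@@H]1COS(=O)(=O)N1C(=O)OC(C)(C)C | starting material (chiral pool, from D-alaninol)
8 | tert-butyl (R)-[1-(3,5-bis(benzyloxy)phenyl)propan-2-yl]carbamate | C[C@H](Cc1cc(OCc2ccccc2)cc(OCc2ccccc2)c1)NC(=O)OC(C)(C)C | intermediate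
9 | tert-butyl (R)-[1-(3,5-bis(benzyloxy)-2-bromophenyl)propan-2-yl]carbamate | C[C@H](Cc1cc(OCc2ccccc2)cc(OCc2ccccc2)c1Br)NC(=O)OC(C)(C)C | intermediate
10 | p-quinol adduct of 9 and 5 | C[C@H](Cc1cc(OCc2ccccc2)cc(OCc2ccccc2)c1C1(O)C=CC(=O)c2c(OC)cc(C)cc21)NC(=O)OC(C)(C)C | intermediate
11 | tert-butyl (R)-[1-{3,5-bis(benzyloxy)-2-(4-hydroxy-5-methoxy-7-methylnaphthalen-1-yl)phenyl}propan-2-yl]carbamate | C[C@H](Cc1cc(OCc2ccccc2)cc(OCc2ccccc2)c1-c1ccc(O)c2c(OC)cc(C)cc12)NC(=O)OC(C)(C)C | intermediate
12 | 4-{2-[(2R)-2-acetamidopropyl]-4,6-bis(benzyloxy)phenyl}-8-methoxy-6-methylnaphthalen-1-yl acetate | C[C@H](Cc1cc(OCc2ccccc2)cc(OCc2ccccc2)c1-c1ccc(OC(C)=O)c2c(OC)cc(C)cc12)NC(C)=O | intermediate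
13 | 4-[(3R)-6,8-bis(benzyloxy)-1,3-dimethyl-3,4-dihydroisoquinolin-5-yl]-8-methoxy-6-methylnaphthalen-1-ol | CC1=N[C@H](C)Cc2c1c(OCc1ccccc1)cc(OCc1ccccc1)c2-c1ccc(O)c2c(OC)cc(C)cc12 | intermediate (common)
14 | 4-[(1R,3R)-6,8-bis(benzyloxy)-1,3-dimethyl-1,2,3,4-tetrahydroisoquinolin-5-yl]-8-methoxy-6-methylnaphthalen-1-ol | C[C@H]1N[C@H](C)Cc2c1c(OCc1ccccc1)cc(OCc1ccccc1)c2-c1ccc(O)c2c(OC)cc(C)cc12 | intermediate
15 | (3R)-6-(benzyloxy)-5-(4-hydroxy-5-methoxy-7-methylnaphthalen-1-yl)-1,3-dimethyl-3,4-dihydroisoquinolin-8-ol | CC1=N[C@H](C)Cc2c1c(O)cc(OCc1ccccc1)c2-c1ccc(O)c2c(OC)cc(C)cc12 | intermediate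
16 | 4-[(3R)-6-(benzyloxy)-8-methoxy-1,3-dimethyl-3,4-dihydroisoquinolin-5-yl]-8-methoxy-6-methylnaphthalen-1-ol | CC1=N[C@H](C)Cc2c1c(OC)cc(OCc1ccccc1)c2-c1ccc(O)c2c(OC)cc(C)cc12 | intermediate
17 | tri-O-benzylmichellamine F | COc1cc(OCc2ccccc2)c(-c2cc(-c3cc(-c4c(OCc5ccccc5)cc(OCc5ccccc5)c5c4C[C@@H](C)N[C@@H]5C)c4cc(C)cc(OC)c4c3O)c(O)c3c(OC)cc(C)cc23)c2c1C(C)=N[C@H](C)C2 | intermediate
18 | michellamine F | COc1cc(O)c(-c2cc(-c3cc(-c4c(O)cc(O)c5c4C[C@@H](C)N[C@@H]5C)c4cc(C)cc(OC)c4c3O)c(O)c3c(OC)cc(C)cc23)c2c1C(C)=N[C@H](C)C2 | target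

## Summary
Total steps: 14.
Longest linear sequence: 11 (steps 1, 2, 3, 6, 7, 8, 9, 11, 12, 13, 14).

Steps most likely to fail, each with a fallback:
1. **Step 13 (proposed new anodic phenoxonium-pool hetero-coupling).** Fallback with known chemistry: Ag2O-mediated mixed oxidative phenolic coupling of 16 with N-formyl-14, NaBH4 reduction of the over-oxidised binaphthylidenediones, and chromatographic separation of the hetero-dimer from the two homodimers (statistical, at most about 50%), then deformylation and step 14.
2. **Step 6 (hindered aryllithium addition to the quinone; electron-transfer reduction and carbonyl regiochemistry).** Fallback: switch to Suzuki–Miyaura coupling. Reduce 5 to the hydroquinone, triflate the non-chelated 1-OH selectively, and couple with the pinacol boronate made from 9 (Pd/SPhos) to give 11 directly.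
3. **Step 11 (peri-selective 8-O-debenzylation, which also governs step 12).** Fallback: abandon the common intermediate for this half and carry the 8-OMe from the start. Begin from O-silylated 3-bromo-5-methoxyphenol, do the Grignard/7 opening, desilylate, brominate the free phenol ortho-selectively (ortho to OH, para to OMe; amine-catalysed NBS), O-benzylate, then run steps 6–9 to reach 16.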